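**Retrosynthetic overview**
1. Target 14 comes from octabenzyl ether 13 by one global hydrogenolysis.
2. The upper pyran ring is formed last, by an invertive Mitsunobu O1–C2 closure of (R)-carbinol 12 (from catalyst-controlled transfer hydrogenation of ketone 11); this makes the 2,4-trans relationship.
3. Key disconnection: the interflavan C4–C8 bond, made from a ketone homoenolate equivalent (β-trifluoroborato ketone 6, C4 as nucleophile) and 8-bromocatechin derivative 9 by a stereospecific Suzuki–Miyaura coupling with inversion.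
4. 6 comes from enone 4 (Claisen–Schmidt of 2 and 3) by Cu-catalysed asymmetric β-borylation; 9 comes from (+)-catechin, whose pyran ring and two stereocentres are bought intact.

Assumption: 1, 3 and 7 are bought as catalogue compounds; the target is read as a (2S,4R), 2,4-trans upper flavan joined 4→8 to (2R,3S)-(+)-catechin. "Penta-O-benzylcatechin-8-yl" below means (2R,3S)-3,5,7-tris(benzyloxy)-2-[3,4-bis(benzyloxy)phenyl]chroman-8-yl.

**Step 1**
Reactants: 1 4-(benzyloxy)-2-hydroxybenzaldehyde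
Product: 2 4-(benzyloxy)-2-(methoxymethoxy)benzaldehyde
Conditions: MOMCl (1.5 equiv), K2CO3 (3 equiv), acetone, 0 °C to rt
Reagents that add atoms: chloromethyl methyl ether, COCCl
Why: Williamson-type O-alkylation to the MOM acetal; the ortho-phenol is masked so that it cannot bind boron or palladium in step 6 and is released exactly when the ring oxygen is needed.

**Step 2**
Reactants: 2 4-(benzyloxy)-2-(methoxymethoxy)benzaldehyde; 3 3',4'-bis(benzyloxy)acetophenone
Product: 4 (2E)-3-[4-(benzyloxy)-2-(methoxymethoxy)phenyl]-1-[3,4-bis(benzyloxy)phenyl]prop-2-en-1-one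
Conditions: KOH (3 equiv), EtOH/THF (2:1), rt, 24 h
Reagents that add atoms: none
Why: Claisen–Schmidt aldol condensation; the ketone enolate adds to the non-enolisable aldehyde and E1cB dehydration gives only the conjugated (E)-enone, with benzyl and MOM ethers stable to base.

**Step 3**
Reactants: 4 (2E)-enone
Product: 6 potassium {(1S)-1-[4-(benzyloxy)-2-(methoxymethoxy)phenyl]-3-[3,4-bis(benzyloxy)phenyl]-3-oxopropyl}trifluoroborate, via pinacol boronate 5 (not isolated)
Conditions: CuCl (5 mol%), (R,S)-Josiphos (6 mol%), NaOtBu (8 mol%), B2pin2 (1.2 equiv), MeOH (2 equiv), THF, rt; then KHF2 (aq, 5 equiv), MeOH, rt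
Reagents that add atoms: bis(pinacolato)diboron, CC1(C)OB(OC1(C)C)B1OC(C)(C)C(C)(C)O1; potassium hydrogen difluoride, F.[F-].[K+]
Why: Yun-type Cu-catalysed enantioselective conjugate borylation; the ligand-bound Cu–Bpin adds boron to one face of the β-carbon and methanol protonates the copper enolate, setting the (S) C–B centre (the future C4), and KHF2 then exchanges pinacol for fluoride without touching that centre. The ligand hand is assigned by analogy with cinnamate-type acceptors and is checked on an aliquot by oxidation to the β-hydroxy ketone; the mirror-image ligand is used if the sense is opposite.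

**Step 4**
Reactants: 7 (+)-catechin
Product: 8 penta-O-benzyl-(+)-catechin, (2R,3S)-3,5,7-tris(benzyloxy)-2-[3,4-bis(benzyloxy)phenyl]chroman
Conditions: NaH (5.5 equiv), BnBr (5.5 equiv), DMF, −20 °C to rt
Reagents that add atoms: benzyl bromide, BrCc1ccccc1
Why: Williamson etherification of the four phenoxides and then the 3-alkoxide under cold anhydrous conditions that avoid ring-opening epimerisation at C2, so the (2R,3S) centres of the chiral pool are kept.

**Step 5**
Reactants: 8 penta-O-benzyl-(+)-catechin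
Product: 9 (2R,3S)-3,5,7-tris(benzyloxy)-2-[3,4-bis(benzyloxy)phenyl]-8-bromochroman
Conditions: NBS (1.05 equiv), CH2Cl2, −40 °C to rt
Reagents that add atoms: N-bromosuccinimide, O=C1CCC(=O)N1Br
Why: Electrophilic aromatic bromination; C8 (between O1 and the 7-benzyloxy group) is the most nucleophilic position of perbenzylated catechin and reacts selectively over C6 and the catechol ring at low temperature, with no stereocentre involved.

**Step 6**
Reactants: 6 potassium β-trifluoroborato ketone; 9 8-bromo-penta-O-benzylcatechin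
Product: 11 (3R)-3-[4-(benzyloxy)-2-hydroxyphenyl]-1-[3,4-bis(benzyloxy)phenyl]-3-(penta-O-benzylcatechin-8-yl)propan-1-one, via MOM ether ketone 10 (not isolated)
Conditions: 6 (1.3 equiv), Pd(OAc)2 (10 mol%), XPhos (20 mol%), K2CO3 (3 equiv), CPME/H2O (7:1), 95 °C; then crude, ZnBr2 (1.5 equiv), n-PrSH (3 equiv), CH2Cl2, 0 °C
Reagents that add atoms: none
Why: Proposed new method: stereospecific Suzuki–Miyaura coupling of a ketone homoenolate equivalent, in which the ketone oxygen chelates boron in a five-membered ring so that the hindered ArPd(XPhos)Br attacks the C–B carbon from the rear (inversion, (S) C–B to (R) C–aryl, forming the C4–C8 bond), while the same O–Pd chelation in the alkylpalladium holds back β-hydride elimination until reductive elimination; the closest known reactions are the invertive couplings of secondary β-trifluoroborato amides and the couplings of primary β-trifluoroborato ketones with aryl halides, and the second stage is a thiol-scavenged Lewis-acid cleavage of the MOM acetal that leaves benzyl ethers and the ketone alone.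

**Step 7**
Reactants: 11 keto-phenol
Product: 12 (1R,3R)-3-[4-(benzyloxy)-2-hydroxyphenyl]-1-[3,4-bis(benzyloxy)phenyl]-3-(penta-O-benzylcatechin-8-yl)propan-1-ol
Conditions: RuCl(p-cymene)[(R,R)-TsDPEN] (2 mol%), HCO2H/Et3N (5:2), DMF, 40 °C
Reagents that add atoms: none
Why: Noyori–Ikariya asymmetric transfer hydrogenation; RuCl(p-cymene)[(R,R)-TsDPEN] delivers hydride to the aryl ketone face that gives the (R) carbinol (aryl versus CH2 discrimination), overriding the remote C3 centre, and the phenol and benzyl ethers are inert.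

**Step 8**
Reactants: 12 (1R,3R)-carbinol
Product: 13 (2S,4R)-7-(benzyloxy)-2-[3,4-bis(benzyloxy)phenyl]-4-(penta-O-benzylcatechin-8-yl)chroman
Conditions: PPh3 (1.5 equiv), DIAD (1.5 equiv), THF (0.02 M), 0 °C to rt
Reagents that add atoms: none
Why: Intramolecular Mitsunobu etherification; the phenoxide displaces the oxyphosphonium at the benzylic carbon in a 6-exo SN2 closure with inversion, (R) carbinol to (2S), which places the 2-aryl group trans to the 4-aryl group, and dilution plus low temperature keep the electron-rich benzylic centre from ionising.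

**Step 9**
Reactants: 13 octabenzyl ether
Product: 14 (2R,3S)-2-(3,4-dihydroxyphenyl)-8-[(2S,4R)-2-(3,4-dihydroxyphenyl)-7-hydroxychroman-4-yl]chroman-3,5,7-triol (target)
Conditions: H2 (1 atm), Pd(OH)2/C (20 wt%), THF/MeOH (1:1), rt
Reagents that add atoms: none
Why: Heterogeneous hydrogenolysis of the eight benzyl ethers under neutral conditions at 1 atm, which spares the cyclic benzylic ethers and the acid-labile 4→8 bond and leaves all four stereocentres untouched.

**Compound list**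
1 | 4-(benzyloxy)-2-hydroxybenzaldehyde | O=Cc1ccc(OCc2ccccc2)cc1O | starting material
2 | 4-(benzyloxy)-2-(methoxymethoxy)benzaldehyde | O=Cc1ccc(OCc2ccccc2)cc1OCOC | intermediate
3 | 3',4'-bis(benzyloxy)acetophenone | CC(=O)c1ccc(OCc2ccccc2)c(OCc2ccccc2)c1 | starting material
4 | (2E)-3-[4-(benzyloxy)-2-(methoxymethoxy)phenyl]-1-[3,4-bis(benzyloxy)phenyl]prop-2-en-1-one | O=C(c1ccc(OCc2ccccc2)c(OCc2ccccc2)c1)/C=C/c1ccc(OCc2ccccc2)cc1OCOC | intermediate
5 | (3S)-3-[4-(benzyloxy)-2-(methoxymethoxy)phenyl]-1-[3,4-bis(benzyloxy)phenyl]-3-(4,4,5,5-tetramethyl-1,3,2-dioxaborolan-2-yl)propan-1-one | O=C(c1ccc(OCc2ccccc2)c(OCc2ccccc2)c1)C[C@@H](c1ccc(OCc2ccccc2)cc1OCOC)B1OC(C)(C)C(C)(C)O1 | intermediate (not isolated)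
6 | potassium {(1S)-1-[4-(benzyloxy)-2-(methoxymethoxy)phenyl]-3-[3,4-bis(benzyloxy)phenyl]-3-oxopropyl}trifluoroborate | O=C(c1ccc(OCc2ccccc2)c(OCc2ccccc2)c1)C[C@@H](c1ccc(OCc2ccccc2)cc1OCOC)[B-](F)(F)F.[K+] | intermediate
7 | (+)-catechin, (2R,3S)-2-(3,4-dihydroxyphenyl)chroman-3,5,7-triol | Oc1cc(O)c2c(c1)O[C@H](c1ccc(O)c(O)c1)[C@@H](O)C2 | starting material
8 | penta-O-benzyl-(+)-catechin | c1ccccc1COc1cc(OCc2ccccc2)c2c(c1)O[C@H](c1ccc(OCc3ccccc3)c(OCc3ccccc3)c1)[C@@H](OCc1ccccc1)C2 | intermediate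
9 | 8-bromo-penta-O-benzyl-(+)-catechin | c1ccccc1COc1cc(OCc2ccccc2)c2c(c1Br)O[C@H](c1ccc(OCc3ccccc3)c(OCc3ccccc3)c1)[C@@H](OCc1ccccc1)C2 | intermediate
10 | (3R)-3-[4-(benzyloxy)-2-(methoxymethoxy)phenyl]-1-[3,4-bis(benzyloxy)phenyl]-3-(penta-O-benzylcatechin-8-yl)propan-1-one | O=C(c1ccc(OCc2ccccc2)c(OCc2ccccc2)c1)C[C@H](c1ccc(OCc2ccccc2)cc1OCOC)c1c(OCc2ccccc2)cc(OCc2ccccc2)c2c1O[C@H](c1ccc(OCc3ccccc3)c(OCc3ccccc3)c1)[C@@H](OCc1ccccc1)C2 | intermediate (not isolated)
11 | (3R)-3-[4-(benzyloxy)-2-hydroxyphenyl]-1-[3,4-bis(benzyloxy)phenyl]-3-(penta-O-benzylcatechin-8-yl)propan-1-one | O=C(c1ccc(OCc2ccccc2)c(OCc2ccccc2)c1)C[C@H](c1ccc(OCc2ccccc2)cc1O)c1c(OCc2ccccc2)cc(OCc2ccccc2)c2c1O[C@H](c1ccc(OCc3ccccc3)c(OCc3ccccc3)c1)[C@@H](OCc1ccccc1)C2 | intermediate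
12 | (1R,3R)-3-[4-(benzyloxy)-2-hydroxyphenyl]-1-[3,4-bis(benzyloxy)phenyl]-3-(penta-O-benzylcatechin-8-yl)propan-1-ol | O[C@@H](c1ccc(OCc2ccccc2)c(OCc2ccccc2)c1)C[C@H](c1ccc(OCc2ccccc2)cc1O)c1c(OCc2ccccc2)cc(OCc2ccccc2)c2c1O[C@H](c1ccc(OCc3ccccc3)c(OCc3ccccc3)c1)[C@@H](OCc1ccccc1)C2 | intermediate
13 | (2S,4R)-7-(benzyloxy)-2-[3,4-bis(benzyloxy)phenyl]-4-(penta-O-benzylcatechin-8-yl)chroman | c1ccccc1COc1ccc2c(c1)O[C@H](c1ccc(OCc3ccccc3)c(OCc3ccccc3)c1)C[C@H]2c1c(OCc3ccccc3)cc(OCc3ccccc3)c2c1O[C@H](c1ccc(OCc3ccccc3)c(OCc3ccccc3)c1)[C@@H](OCc1ccccc1)C2 | intermediate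
14 | (2R,3S)-2-(3,4-dihydroxyphenyl)-8-[(2S,4R)-2-(3,4-dihydroxyphenyl)-7-hydroxychroman-4-yl]chroman-3,5,7-triol | Oc1ccc2c(c1)O[C@H](c1ccc(O)c(O)c1)C[C@H]2c1c(O)cc(O)c2c1O[C@H](c1ccc(O)c(O)c1)[C@@H](O)C2 | target

**Totals**
Total steps: 9. Longest linear sequence: 7 (steps 1, 2, 3, 6, 7, 8, 9).

**Three steps most likely to fail**

Step 6 (hindered secondary benzylic homoenolate coupling; risks are slow transmetalation, protodeboronation, β-hydride elimination back to 4, and partial loss of stereochemical fidelity). The fallback sets out from 2 and comes back at 10. Wittig olefination of 2 with Ph3P=CHC(O)N(OMe)Me (toluene, 80 °C) gives (2E)-3-[4-(benzyloxy)-2-(methoxymethoxy)phenyl]-N-methoxy-N-methylprop-2-enamide F1. The CuCl/Josiphos borylation of step 3 gives the (3S)-pinacol boronate amide F2, and KHF2 turns it into the potassium (S)-β-trifluoroborato amide F3. This more strongly chelating amide homoenolate, the substrate class for which invertive coupling is documented, is coupled with 9 under the palladium conditions of step 6 to give the (3R)-diaryl propanamide F4. Addition of 3,4-bis(benzyloxy)phenyllithium (from 4-bromo-1,2-bis(benzyloxy)benzene and n-BuLi, THF, −78 °C) to F4 gives ketone 10, which is deprotected to 11 as in step 6.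

Step 8 (the electron-rich benzylic oxyphosphonium may ionise, giving a cis/trans mixture at C2). The fallback sets out from 11 and comes back at 13. The phenol is converted (Tf2O, pyridine, CH2Cl2, 0 °C) into the aryl triflate ketone F5. Transfer hydrogenation with RuCl(p-cymene)[(S,S)-TsDPEN] gives the (1R,3S)-triflate carbinol F6. Pd-catalysed intramolecular C–O coupling (Pd(OAc)2, 2-(di-tert-butylphosphino)-1,1'-binaphthyl, K3PO4, toluene, 80 °C) then joins the carbinol oxygen to the aryl carbon; no bond at the carbinol carbon is broken, so the (S) centre is carried unchanged into 13.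

Step 3 (enantioselectivity on this electron-rich β-aryl enone, and stability of the benzylic boron species). The fallback sets out from 4 (with 9) and comes back at 10. A nickel-catalysed reductive conjugate arylation (NiCl2(dme) 10 mol%, neocuproine 10 mol%, Et3SiCl 1.5 equiv, Mn powder 2 equiv, DMF, 40 °C) joins the enone β-carbon and the aryl bromide through a silyloxyallyl nickel homoenolate without any boron intermediate. It gives the (Z)-triethylsilyl enol ether F7 as a mixture of C3 epimers. TBAF/AcOH (THF, 0 °C) releases 10 together with its (3S) epimer F8; the two are diastereomers because of the enantiopure catechin unit and are separated by chromatography.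

**Further compounds**
F1 | step 6 | (2E)-3-[4-(benzyloxy)-2-(methoxymethoxy)phenyl]-N-methoxy-N-methylprop-2-enamide | CON(C)C(=O)/C=C/c1ccc(OCc2ccccc2)cc1OCOC
F2 | step 6 | (3S)-3-[4-(benzyloxy)-2-(methoxymethoxy)phenyl]-N-methoxy-N-methyl-3-(4,4,5,5-tetramethyl-1,3,2-dioxaborolan-2-yl)propanamide | CON(C)C(=O)C[C@@H](c1ccc(OCc2ccccc2)cc1OCOC)B1OC(C)(C)C(C)(C)O1
F3 | step 6 | potassium {(1S)-1-[4-(benzyloxy)-2-(methoxymethoxy)phenyl]-3-[methoxy(methyl)amino]-3-oxopropyl}trifluoroborate | CON(C)C(=O)C[C@@H](c1ccc(OCc2ccccc2)cc1OCOC)[B-](F)(F)F.[K+]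
F4 | step 6 | (3R)-3-[4-(benzyloxy)-2-(methoxymethoxy)phenyl]-N-methoxy-N-methyl-3-(penta-O-benzylcatechin-8-yl)propanamide | CON(C)C(=O)C[C@H](c1ccc(OCc2ccccc2)cc1OCOC)c1c(OCc2ccccc2)cc(OCc2ccccc2)c2c1O[C@H](c1ccc(OCc3ccccc3)c(OCc3ccccc3)c1)[C@@H](OCc1ccccc1)C2
F5 | step 8 | 5-(benzyloxy)-2-[(1R)-3-[3,4-bis(benzyloxy)phenyl]-3-oxo-1-(penta-O-benzylcatechin-8-yl)propyl]phenyl trifluoromethanesulfonate | O=C(c1ccc(OCc2ccccc2)c(OCc2ccccc2)c1)C[C@H](c1ccc(OCc2ccccc2)cc1OS(=O)(=O)C(F)(F)F)c1c(OCc2ccccc2)cc(OCc2ccccc2)c2c1O[C@H](c1ccc(OCc3ccccc3)c(OCc3ccccc3)c1)[C@@H](OCc1ccccc1)C2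
F6 | step 8 | 5-(benzyloxy)-2-[(1R,3S)-3-[3,4-bis(benzyloxy)phenyl]-3-hydroxy-1-(penta-O-benzylcatechin-8-yl)propyl]phenyl trifluoromethanesulfonate | O[C@H](c1ccc(OCc2ccccc2)c(OCc2ccccc2)c1)C[C@H](c1ccc(OCc2ccccc2)cc1OS(=O)(=O)C(F)(F)F)c1c(OCc2ccccc2)cc(OCc2ccccc2)c2c1O[C@H](c1ccc(OCc3ccccc3)c(OCc3ccccc3)c1)[C@@H](OCc1ccccc1)C2
F7 | step 3 | {[(1Z)-3-[4-(benzyloxy)-2-(methoxymethoxy)phenyl]-1-[3,4-bis(benzyloxy)phenyl]-3-(penta-O-benzylcatechin-8-yl)prop-1-en-1-yl]oxy}triethylsilane, mixture of C3 epimers | CC[Si](CC)(CC)O/C(c1ccc(OCc2ccccc2)c(OCc2ccccc2)c1)=C\C(c1ccc(OCc2ccccc2)cc1OCOC)c1c(OCc2ccccc2)cc(OCc2ccccc2)c2c1O[C@H](c1ccc(OCc3ccccc3)c(OCc3ccccc3)c1)[C@@H](OCc1ccccc1)C2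
F8 | step 3 | (3S)-3-[4-(benzyloxy)-2-(methoxymethoxy)phenyl]-1-[3,4-bis(benzyloxy)phenyl]-3-(penta-O-benzylcatechin-8-yl)propan-1-one (C3 epimer of 10) | O=C(c1ccc(OCc2ccccc2)c(OCc2ccccc2)c1)C[C@@H](c1ccc(OCc2ccccc2)cc1OCOC)c1c(OCc2ccccc2)cc(OCc2ccccc2)c2c1O[C@H](c1ccc(OCc3ccccc3)c(OCc3ccccc3)c1)[C@@H](OCc1ccccc1)C2
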